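**Strategy.** Everything rests on the 1,4-relationship between the C2 oxygen and the C19 carbon across C3–C4 in ring A (C1–C5, C10): it is the retron of a zinc-carbenoid homologation of a β-keto ester. In one operation the key step inserts C3 between the ketone carbon C2 and the ester-bearing C4 of a cyclopentanone, turning the five-membered ring C10–C1–C2–C4–C5 into six-membered ring A, and methylates C4 to the quaternary stereocentre. Its precursor is a trans-fused hydrindanone β-keto ester, assembled on the monoketal of 2,6-dimethylbenzoquinone (ring B) by asymmetric malonate addition, trans-alkylation and Claisen closure; the butenolide side chain is attached last through a C9 enol triflate.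

Key step: step 6

Remark: labdane numbering of the target is used for every intermediate (ring A = C1–C5 and C10; ring B = C5–C10; C18 and C19 on C4; C20 on C10; α is the face opposite C20); the catalyst enantiomer in step 2 is assigned by analogy with cyclohex-2-enone.

**Step 1**
Reactants: 1 2,6-dimethylphenol
Product: 3 4,4-dimethoxy-2,6-dimethylcyclohexa-2,5-dien-1-one, via 4-methoxy-2,6-dimethylphenol 2 (not isolated)
Conditions: PhI(OAc)2 (2.1 equiv), MeOH, 0 °C → rt
Reagents that add atoms: methanol CO
Why: Two successive hypervalent-iodine oxidations (oxidative dearomatisation) trap the phenoxenium ion with methanol at the free para position, first to the phenol 2 and then to the quinone monoketal; no stereocentre is formed.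

**Step 2**
Reactants: 3 4,4-dimethoxy-2,6-dimethylcyclohexa-2,5-dien-1-one; 4 dimethyl malonate
Product: 5 dimethyl 2-[(1R)-2,2-dimethoxy-4,6-dimethyl-5-oxocyclohex-3-en-1-yl]propanedioate (C10 epimers)
Conditions: LiAl[(R)-1,1'-bi-2-naphtholate]2 (10 mol %), KOtBu (9 mol %), 4 Å molecular sieves, THF, rt
Reagents that add atoms: none
Why: Catalytic asymmetric Michael addition of a malonate to a cyclic enone under Lewis acid/Brønsted base bimetallic catalysis desymmetrises the dienone and should set C5 as (R) by attack on one enantiotopic β-carbon face, the sense being that of cyclohex-2-enone, where the (R)-catalyst gives the (R)-adduct; the C10–H centre formed on protonation is inconsequential.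

**Step 3**
Reactants: 5 Michael adduct; 6 2-bromo-N-methoxy-N-methylacetamide
Product: 7 dimethyl 2-[(1S,6S)-2,2-dimethoxy-6-{2-[methoxy(methyl)amino]-2-oxoethyl}-4,6-dimethyl-5-oxocyclohex-3-en-1-yl]propanedioate
Conditions: LiN(iPr)2 (2.2 equiv), THF, −78 °C; then 6, DMPU, −78 → −20 °C
Reagents that add atoms: none
Why: Dianion alkylation occurs at the more reactive ketone enolate carbon C10 and anti to the bulky C5 substituent (2,3-trans rule for cyclohexanone enolates), which should set the C10 quaternary centre with the C1 arm trans to the C4 arm.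

**Step 4**
Reactants: 7 malonate Weinreb amide
Product: 8 methyl 2-[(1S,6S)-2,2-dimethoxy-6-{2-[methoxy(methyl)amino]-2-oxoethyl}-4,6-dimethyl-5-oxocyclohex-3-en-1-yl]acetate
Conditions: LiCl, H2O, DMSO, 140 °C
Reagents that add atoms: none
Why: Krapcho dealkoxycarbonylation removes one malonate ester by chloride attack on its methyl group and decarboxylation, leaving the C4H2–C19O2Me arm under conditions that spare the ketal, the enone and the Weinreb amide; C10 is already quaternary, so aromatisation is impossible.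

**Step 5**
Reactants: 8 ester Weinreb amide
Product: 9 methyl (3aS,7aS)-4,4-dimethoxy-6,7a-dimethyl-2,7-dioxo-2,3,3a,4,7,7a-hexahydro-1H-indene-3-carboxylate (trans-fused; C4 epimers and enol)
Conditions: LiN(SiMe3)2 (2.2 equiv), THF, −78 → 0 °C; aq. NH4Cl
Reagents that add atoms: none
Why: Intramolecular Claisen (Dieckmann-type) acylation, in which the ester enolate (more acidic than the amide α-CH2) attacks the Weinreb amide in a 5-exo-trig closure through a chelated tetrahedral intermediate, fixes the ketone at C2 and the ester on C4 and gives the trans ring fusion because the two arms are trans.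

**Step 6**
Reactants: 9 trans-hydrindanone β-keto ester
Product: 13 methyl (1S,4aS,8aR)-8,8-dimethoxy-1,4a,6-trimethyl-3,5-dioxo-1,2,3,4,4a,5,8,8a-octahydronaphthalene-1-carboxylate, via zinc cyclopropanolate 10 (not isolated), via ring-expanded zinc enolate 11 (not isolated), via zinc homoenolate 12 (not isolated)
Conditions: Et2Zn (6 equiv), CH2I2 (6 equiv), CH2Cl2, 0 °C, then 9; Me3SiCl (0.2 equiv), 0 °C → rt; aq. NH4Cl
Reagents that add atoms: diiodomethane ICI
Why: Et2Zn deprotonates the β-keto ester, the zinc enolate is alkylated at C4 by EtZnCH2I, and the resulting β-zincio ketone closes onto the C2 carbonyl (3-exo-trig) to the donor–acceptor cyclopropanolate 10, whose C2–C4 bond fragments so that the new CH2 (C3) sits between C2 and C4 in the six-membered γ-keto ester enolate 11. With excess carbenoid and catalytic Me3SiCl the enolate carbon C4 is alkylated a second time to the β-zincio ester 12, which is protonated on work-up to the C18 methyl group. The closest known reaction type is the zinc-carbenoid (Furukawa reagent) chain extension of β-keto esters to γ-keto esters, known in its ring-expansion mode for cyclic β-keto esters and in its tandem α-methylation mode through the homoenolate; the two modes are combined here on one substrate. Ring A is not closed anew but arises from the five-membered ring C10–C1–C2–C4–C5 by a net 1,2-acyl shift (three-membered ring closure, then fragmentation). The new quaternary stereocentre C4 should be set by the 10β-methyl group and the β-methoxy group of the C6 ketal, both syn-axial to the β-face of C4, so that the second CH2 enters equatorially (α) and the ester stays axial (β). The step needs chemoselectivity for the enolate over the C7=C8 double bond, which is secured because that bond belongs to an electron-poor enone that electrophilic zinc carbenoids do not cyclopropanate.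

**Step 7**
Reactants: 13 ketal diketo ester
Product: 14 methyl (1S,4aS,8aR)-1,4a,6-trimethyl-3,5,8-trioxo-1,2,3,4,4a,5,8,8a-octahydronaphthalene-1-carboxylate
Conditions: 1 M aq. HCl, THF, rt
Reagents that add atoms: water O
Why: Acid hydrolysis of the dimethyl ketal unmasks the C6 ketone, and the now epimerisable C5 should stay in the thermodynamically preferred trans ring fusion.

**Step 8**
Reactants: 14 enedione keto ester
Product: 15 4β-(hydroxymethyl)-4α,8,10β-trimethyl-trans-decalin-2α,6α,9-triol (5α-H; C8 and C9 epimers)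
Conditions: Li (excess), NH3(l), THF, EtOH, −78 → −33 °C; NH4Cl
Reagents that add atoms: none
Why: Dissolving-metal reduction (Birch and Bouveault–Blanc type) reduces the enedione, the C2 ketone and the hindered ester in one pot and, being thermodynamically controlled, should give the equatorial 2α- and 6α-alcohols, whereas hydride reagents would give the axial epimers because the β-face is blocked by C19 and C20; the C8 and C9 mixtures converge in step 12.

**Step 9**
Reactants: 15 tetraol
Product: 16 2α,19-bis(tert-butyldimethylsilyl) ether of 15 (6α-OH and 9-OH free)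
Conditions: TBSCl (2.2 equiv), imidazole, DMF, 0 °C
Reagents that add atoms: tert-butyl(chloro)dimethylsilane CC(C)(C)[Si](C)(C)Cl
Why: Steric discrimination in silyl ether formation: the primary C19 and the unhindered equatorial C2 hydroxyls should react, while the C6 hydroxyl (next to C5 and peri to C18) and the C9 hydroxyl (between quaternary C10 and C8) should not.

**Step 10**
Reactants: 16 bis-silyl ether diol
Product: 17 6α-acetate of 16 (9-OH free)
Conditions: Ac2O, pyridine, DMAP (cat.), CH2Cl2, 0 °C → rt
Reagents that add atoms: acetic anhydride CC(=O)OC(C)=O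
Why: Acylation of the remaining accessible C6 hydroxyl, the C9 hydroxyl between the quaternary C10 and the methyl-bearing C8 being too hindered to compete.

**Step 11**
Reactants: 17 acetate alcohol
Product: 18 6α-acetoxy-2α,19-bis(tert-butyldimethylsilyloxy)-9-ketone (C8 epimers)
Conditions: Dess–Martin periodinane, NaHCO3, CH2Cl2, rt
Reagents that add atoms: none
Why: Dess–Martin oxidation of the hindered secondary C9 alcohol under buffered conditions that tolerate the acetate and the silyl ethers; both C8 epimers are carried on.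

**Step 12**
Reactants: 18 C9 ketone
Product: 19 C8=C9 enol triflate (9-trifluoromethanesulfonyloxy-8-ene)
Conditions: Tf2O, 2,6-di-tert-butyl-4-methylpyridine, CH2Cl2, 0 °C → rt
Reagents that add atoms: trifluoromethanesulfonic anhydride O=S(=O)(OS(=O)(=O)C(F)(F)F)C(F)(F)F
Why: O-Triflation of the ketone with a hindered pyridine base gives the only possible enol triflate (toward C8, because C10 is quaternary) without enolate chemistry next to the acetate.

**Step 13**
Reactants: 19 enol triflate; 20 tributyl(vinyl)stannane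
Product: 21 6α-acetoxy-2α,19-bis(tert-butyldimethylsilyloxy)-9-vinyl-8-ene (C8=C9–C11=C12 diene)
Conditions: Pd(PPh3)4 (cat.), LiCl, THF, 65 °C
Reagents that add atoms: none
Why: Stille coupling of the tetrasubstituted enol triflate under neutral conditions installs C11 and C12 as the vinyl group of a 1,3-diene.

**Step 14**
Reactants: 21 diene; 22 4-bromofuran-2(5H)-one
Product: 24 2α,19-bis(tert-butyldimethylsilyl) ether of the target, via B-alkyl-9-BBN adduct 23 (not isolated)
Conditions: 9-BBN, THF, 0 °C → rt; then 22, PdCl2(dppf) (cat.), AsPh3, K3PO4, DMF/H2O, rt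
Reagents that add atoms: none
Why: 9-BBN should hydroborate only the monosubstituted terminal alkene of the diene (boron on C12), and B-alkyl Suzuki–Miyaura coupling with the β-bromobutenolide then forms the C12–C13 bond under a mild base that spares the acetate.

**Step 15**
Reactants: 24 bis-silyl ether
Product: 25 CNP0231903.1, (2R,4S,5R,6S,10S)-6α-acetoxy-2α,19-dihydroxylabda-8,13-dien-15,16-olide
Conditions: HF·pyridine, pyridine, THF, 0 °C → rt
Reagents that add atoms: none
Why: Fluoride cleavage of both silyl ethers under buffered conditions should leave the acetate, the butenolide and the tetrasubstituted alkene untouched.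

**Compound list**

1 | 2,6-dimethylphenol | Cc1cccc(C)c1O | starting material
2 | 4-methoxy-2,6-dimethylphenol | COc1cc(C)c(O)c(C)c1 | intermediate (not isolated)
3 | 4,4-dimethoxy-2,6-dimethylcyclohexa-2,5-dien-1-one | COC1(OC)C=C(C)C(=O)C(C)=C1 | intermediate
4 | dimethyl malonate | COC(=O)CC(=O)OC | starting material
5 | dimethyl 2-[(1R)-2,2-dimethoxy-4,6-dimethyl-5-oxocyclohex-3-en-1-yl]propanedioate (C10 epimers) | COC1(OC)C=C(C)C(=O)C(C)[C@@H]1C(C(=O)OC)C(=O)OC | intermediate
6 | 2-bromo-N-methoxy-N-methylacetamide | CON(C)C(=O)CBr | starting material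
7 | dimethyl 2-[(1S,6S)-2,2-dimethoxy-6-{2-[methoxy(methyl)amino]-2-oxoethyl}-4,6-dimethyl-5-oxocyclohex-3-en-1-yl]propanedioate | COC1(OC)C=C(C)C(=O)[C@@](C)(CC(=O)N(C)OC)[C@@H]1C(C(=O)OC)C(=O)OC | intermediate
8 | methyl 2-[(1S,6S)-2,2-dimethoxy-6-{2-[methoxy(methyl)amino]-2-oxoethyl}-4,6-dimethyl-5-oxocyclohex-3-en-1-yl]acetate | COC1(OC)C=C(C)C(=O)[C@@](C)(CC(=O)N(C)OC)[C@@H]1CC(=O)OC | intermediate
9 | methyl (3aS,7aS)-4,4-dimethoxy-6,7a-dimethyl-2,7-dioxo-2,3,3a,4,7,7a-hexahydro-1H-indene-3-carboxylate (trans-fused, 5α-H, 10β-methyl; C4 epimers) | COC1(OC)C=C(C)C(=O)[C@@]2(C)CC(=O)C(C(=O)OC)[C@H]12 | intermediate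
10 | ethylzinc cyclopropanolate (C3 methylene bridging C2 and C4 of 9) | COC1(OC)C=C(C)C(=O)[C@@]2(C)CC3(O[Zn]CC)CC3(C(=O)OC)[C@H]12 | intermediate (not isolated)
11 | ring-expanded ethylzinc ester enolate (C2 ketone, C3 methylene, C4 enolate) | COC1(OC)C=C(C)C(=O)[C@@]2(C)CC(=O)CC(=C(OC)O[Zn]CC)[C@H]12 | intermediate (not isolated)
12 | zinc homoenolate (4α-CH2ZnEt, 4β-CO2Me) | COC1(OC)C=C(C)C(=O)[C@@]2(C)CC(=O)C[C@](C[Zn]CC)(C(=O)OC)[C@H]12 | intermediate (not isolated)
13 | methyl (1S,4aS,8aR)-8,8-dimethoxy-1,4a,6-trimethyl-3,5-dioxo-1,2,3,4,4a,5,8,8a-octahydronaphthalene-1-carboxylate (2,9-dioxo, 6,6-dimethoxy, 4α-methyl, 4β-CO2Me) | COC1(OC)C=C(C)C(=O)[C@@]2(C)CC(=O)C[C@](C)(C(=O)OC)[C@H]12 | intermediate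
14 | methyl (1S,4aS,8aR)-1,4a,6-trimethyl-3,5,8-trioxo-1,2,3,4,4a,5,8,8a-octahydronaphthalene-1-carboxylate (2,6,9-trioxo) | O=C1C=C(C)C(=O)[C@@]2(C)CC(=O)C[C@](C)(C(=O)OC)[C@H]12 | intermediate
15 | 4β-(hydroxymethyl)-4α,8,10β-trimethyl-trans-decalin-2α,6α,9-triol (5α-H; C8 and C9 epimers) | O[C@H]1CC(C)C(O)[C@@]2(C)C[C@@H](O)C[C@](C)(CO)[C@H]12 | intermediate
16 | 2α,19-bis(tert-butyldimethylsilyl) ether of 15 | O[C@H]1CC(C)C(O)[C@@]2(C)C[C@@H](O[Si](C)(C)C(C)(C)C)C[C@](C)(CO[Si](C)(C)C(C)(C)C)[C@H]12 | intermediate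
17 | 6α-acetate of 16 | CC(=O)O[C@H]1CC(C)C(O)[C@@]2(C)C[C@@H](O[Si](C)(C)C(C)(C)C)C[C@](C)(CO[Si](C)(C)C(C)(C)C)[C@H]12 | intermediate
18 | 6α-acetoxy-2α,19-bis(tert-butyldimethylsilyloxy)-9-ketone (C8 epimers) | CC(=O)O[C@H]1CC(C)C(=O)[C@@]2(C)C[C@@H](O[Si](C)(C)C(C)(C)C)C[C@](C)(CO[Si](C)(C)C(C)(C)C)[C@H]12 | intermediate
19 | C8=C9 enol triflate of 18 | CC(=O)O[C@H]1CC(C)=C(OS(=O)(=O)C(F)(F)F)[C@@]2(C)C[C@@H](O[Si](C)(C)C(C)(C)C)C[C@](C)(CO[Si](C)(C)C(C)(C)C)[C@H]12 | intermediate
20 | tributyl(vinyl)stannane | C=C[Sn](CCCC)(CCCC)CCCC | starting material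
21 | 6α-acetoxy-2α,19-bis(tert-butyldimethylsilyloxy)-9-vinyl-8-ene | CC(=O)O[C@H]1CC(C)=C(C=C)[C@@]2(C)C[C@@H](O[Si](C)(C)C(C)(C)C)C[C@](C)(CO[Si](C)(C)C(C)(C)C)[C@H]12 | intermediate
22 | 4-bromofuran-2(5H)-one | O=C1C=C(Br)CO1 | starting material
23 | B-alkyl-9-BBN adduct of 21 (boron on C12) | CC(=O)O[C@H]1CC(C)=C(CCB3C4CCCC3CCC4)[C@@]2(C)C[C@@H](O[Si](C)(C)C(C)(C)C)C[C@](C)(CO[Si](C)(C)C(C)(C)C)[C@H]12 | intermediate (not isolated)
24 | 2α,19-bis(tert-butyldimethylsilyl) ether of the target | CC(=O)O[C@H]1CC(C)=C(CCC2=CC(=O)OC2)[C@@]2(C)C[C@@H](O[Si](C)(C)C(C)(C)C)C[C@](C)(CO[Si](C)(C)C(C)(C)C)[C@H]12 | intermediate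
25 | CNP0231903.1, (2R,4S,5R,6S,10S)-6α-acetoxy-2α,19-dihydroxylabda-8,13-dien-15,16-olide | CC(=O)O[C@H]1CC(C)=C(CCC2=CC(=O)OC2)[C@@]2(C)C[C@@H](O)C[C@](C)(CO)[C@H]12 | target

**Step count.** Total: 15 steps. Longest linear sequence: 15 steps, from 2,6-dimethylphenol 1.

**Steps most likely to fail**

1. Step 6. The second methylene transfer to the hindered, fully substituted zinc enolate may stall, leaving the C4–H ester, or facial control at C4 may be incomplete. The fallback sets out from 9 and separates ring expansion from methylation with radical and enolate chemistry. NaH and excess CH2Br2 in THF/HMPA should give the bromomethyl keto ester F1. Bu3SnH and AIBN in benzene at 80 °C (Dowd–Beckwith ring expansion) should give the γ-keto ester F2. HC(OMe)3, MeOH and TsOH should mask the C2 ketone as the bis-ketal F3. LiN(iPr)2 in THF at −78 °C followed by MeI should methylate the ester enolate from the α-face to the methylated bis-ketal F4. 1 M aq. HCl in THF then removes both ketals, and the route is rejoined at 14.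

2. Step 2. The α-methyl groups may make the conjugate addition slow and reversible and weaken the enantiofacial discrimination. The fallback sets out from 4 and runs the same catalytic addition on the parent dienone 4,4-dimethoxycyclohexa-2,5-dien-1-one F5 (commercial, the established unsubstituted cyclic enone class), which should give the adduct F6. Dianion methylation (LiN(iPr)2, MeI) should give the C10-methyl ketone F7. Dianion alkylation with 6 should give the quaternary Weinreb amide F8, and Krapcho conditions the monoester F9. I2 and pyridine in CH2Cl2 should give the α-iodoenone F10, and Stille methylation (Me4Sn, Pd(PPh3)4, CuI, DMF) brings in the C8 methyl group; the route is rejoined at 8.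

3. Step 9. Silylation may not discriminate cleanly between the C2 and C6 secondary hydroxyls. The fallback sets out from 13 and keeps C6 masked as its ketal during silylation. H2 over Pd/C should give the saturated ketal diketo ester F11. Li/NH3/EtOH should give the ketal triol F12. TBSCl and imidazole should give the bis-silyl ether F13, where only the strongly hindered C9 hydroxyl competes. PPTS in acetone/H2O should give the 6-ketone F14, and a second Li/NH3/EtOH reduction should give the 6α-alcohol; the route is rejoined at 16.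

**Further compounds**

F1 | step 6 | methyl 3-(bromomethyl)-4,4-dimethoxy-6,7a-dimethyl-2,7-dioxo-hexahydroindene-3-carboxylate (bromomethyl on C4 of 9) | COC1(OC)C=C(C)C(=O)[C@@]2(C)CC(=O)C(CBr)(C(=O)OC)[C@H]12
F2 | step 6 | methyl 8,8-dimethoxy-4a,6-dimethyl-3,5-dioxo-octahydronaphthalene-1-carboxylate (13 without the C18 methyl; C4 epimers) | COC1(OC)C=C(C)C(=O)[C@@]2(C)CC(=O)CC(C(=O)OC)[C@H]12
F3 | step 6 | C2 dimethyl ketal of F2 | COC1(OC)C=C(C)C(=O)[C@@]2(C)CC(OC)(OC)CC(C(=O)OC)[C@H]12
F4 | step 6 | C2 dimethyl ketal of 13 (4α-methyl, 4β-CO2Me) | COC1(OC)C=C(C)C(=O)[C@@]2(C)CC(OC)(OC)C[C@](C)(C(=O)OC)[C@H]12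
F5 | step 2 | 4,4-dimethoxycyclohexa-2,5-dien-1-one | COC1(OC)C=CC(=O)C=C1
F6 | step 2 | dimethyl 2-[(1R)-2,2-dimethoxy-5-oxocyclohex-3-en-1-yl]propanedioate | COC1(OC)C=CC(=O)C[C@@H]1C(C(=O)OC)C(=O)OC
F7 | step 2 | dimethyl 2-[(1R)-2,2-dimethoxy-6-methyl-5-oxocyclohex-3-en-1-yl]propanedioate (C6 epimers) | COC1(OC)C=CC(=O)C(C)[C@@H]1C(C(=O)OC)C(=O)OC
F8 | step 2 | dimethyl 2-[(1S,6S)-2,2-dimethoxy-6-{2-[methoxy(methyl)amino]-2-oxoethyl}-6-methyl-5-oxocyclohex-3-en-1-yl]propanedioate | COC1(OC)C=CC(=O)[C@@](C)(CC(=O)N(C)OC)[C@@H]1C(C(=O)OC)C(=O)OC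
F9 | step 2 | methyl 2-[(1S,6S)-2,2-dimethoxy-6-{2-[methoxy(methyl)amino]-2-oxoethyl}-6-methyl-5-oxocyclohex-3-en-1-yl]acetate | COC1(OC)C=CC(=O)[C@@](C)(CC(=O)N(C)OC)[C@@H]1CC(=O)OC
F10 | step 2 | 4-iodo analogue of F9 (α-iodoenone) | COC1(OC)C=C(I)C(=O)[C@@](C)(CC(=O)N(C)OC)[C@@H]1CC(=O)OC
F11 | step 9 | 7,8-dihydro derivative of 13 (C8 epimers) | COC1(OC)CC(C)C(=O)[C@@]2(C)CC(=O)C[C@](C)(C(=O)OC)[C@H]12
F12 | step 9 | 6,6-dimethoxy-2α,9,19-triol (C8 and C9 epimers) | COC1(OC)CC(C)C(O)[C@@]2(C)C[C@@H](O)C[C@](C)(CO)[C@H]12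
F13 | step 9 | 2α,19-bis(tert-butyldimethylsilyl) ether of F12 | COC1(OC)CC(C)C(O)[C@@]2(C)C[C@@H](O[Si](C)(C)C(C)(C)C)C[C@](C)(CO[Si](C)(C)C(C)(C)C)[C@H]12
F14 | step 9 | 9-hydroxy-2α,19-bis(tert-butyldimethylsilyloxy)-6-ketone | O=C1CC(C)C(O)[C@@]2(C)C[C@@H](O[Si](C)(C)C(C)(C)C)C[C@](C)(CO[Si](C)(C)C(C)(C)C)[C@H]12
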